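The route rests on an intramolecular Diels–Alder disconnection of ring B (C2–C3=C4–C5–C6–C7) of the trans-decalin: the C5–C6 and C2–C7 bonds are made together, which closes ring A (C1, C2, C7–C10) at the same time. The exocyclic methylene at C8, next to the ring-fusion carbon C7, is read as a former ketone and C6–C7 as a former alkyne, so the precursor is an acyclic dienyl ynone in which C1 and C10 already carry the acrylate and the side-chain ester. Cycloaddition sets C2 from C1; C7 is then set by conjugate reduction and axial protonation, and C8 is methylenated.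

Key step: step 13

Remark on labels: C1 bears the acrylic acid, C2 and C7 are the ring-fusion carbons, ring B is C2–C3=C4(CH2OH)–C5–C6–C7, ring A is C1–C2–C7–C8(=CH2)–C9–C10(O-acyl).

Assumption: compounds 1, 2, 5, 6, 10 and 15 are taken as commercial. The carbinol carbon that becomes C8 and the acetal carbon of the oxan-2-yl group are carried as epimer mixtures, because both disappear later.

Step 1
Reactants: 1 3-(trimethylsilyl)prop-2-ynal; 2 tert-butyl prop-2-enoate
Product: 3 tert-butyl 2-[1-hydroxy-3-(trimethylsilyl)prop-2-yn-1-yl]prop-2-enoate (racemic)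
Conditions: DABCO (20 mol %), neat, rt
Reagents that add atoms: none
Why: Morita–Baylis–Hillman reaction, in which the ammonium enolate formed from DABCO and the acrylate adds to the carbonyl carbon of the electrophilic ynal; the carbinol centre is racemic and is erased in step 2.

Step 2
Reactants: 3 tert-butyl 2-[1-hydroxy-3-(trimethylsilyl)prop-2-yn-1-yl]prop-2-enoate
Product: 4 tert-butyl (2Z)-2-(bromomethyl)-5-(trimethylsilyl)pent-2-en-4-ynoate
Conditions: N-bromosuccinimide, Me2S, CH2Cl2, 0 °C → rt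
Reagents that add atoms: N-bromosuccinimide, O=C1CCC(=O)N1Br
Why: Corey–Kim-type activation of the allylic alcohol as an alkoxysulfonium salt and SN2′ delivery of bromide to the methylene terminus should give the rearranged primary bromide as the thermodynamically preferred Z isomer (alkynyl trans to the ester).

Step 3
Reactants: 5 3-[tri(propan-2-yl)silyl]prop-2-ynal; 6 ethyl acetate
Product: 7 ethyl 3-hydroxy-5-[tri(propan-2-yl)silyl]pent-4-ynoate (racemic)
Conditions: LiN(iPr)2, THF, −78 °C; then 5; AcOH quench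
Reagents that add atoms: none
Why: Acetate aldol addition of the lithium enolate to the aldehyde carbon of the ynal (1,2-addition at −78 °C); the new carbinol centre is racemic, which does not matter because it becomes the ketone carbon C8 in step 13.

Step 4
Reactants: 7 ethyl 3-hydroxy-5-[tri(propan-2-yl)silyl]pent-4-ynoate
Product: 8 ethyl 3-[(triethylsilyl)oxy]-5-[tri(propan-2-yl)silyl]pent-4-ynoate
Conditions: Et3SiCl, imidazole, CH2Cl2, 0 °C → rt
Reagents that add atoms: chlorotriethylsilane, CC[Si](Cl)(CC)CC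
Why: Standard O-silylation of a secondary alcohol, which blocks β-elimination and retro-aldol cleavage in the following steps.

Step 5
Reactants: 8 ethyl 3-[(triethylsilyl)oxy]-5-[tri(propan-2-yl)silyl]pent-4-ynoate
Product: 9 3-[(triethylsilyl)oxy]-5-[tri(propan-2-yl)silyl]pent-4-ynal
Conditions: iBu2AlH (1.1 equiv), CH2Cl2, −78 °C; aq. potassium sodium tartrate
Reagents that add atoms: none
Why: Partial reduction of the ester, which stops at the aldehyde stage because the tetrahedral aluminium hemiacetal is stable at −78 °C.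

Step 6
Reactants: 10 methyl [(4S)-2,2-dimethyl-1,3-dioxolan-4-yl]acetate
Product: 13 methyl 2-[(4S)-2,2-dimethyl-1,3-dioxolan-4-yl]prop-2-enoate, via Mannich base 11 (not isolated), via trimethylammonium iodide 12 (not isolated)
Conditions: LiN(iPr)2, THF, −78 °C; Me2N=CH2 I, −78 → 0 °C; then MeI, MeOH, rt; then aq. NaHCO3, CH2Cl2, rt
Reagents that add atoms: N,N-dimethylmethyleneiminium iodide, C=[N+](C)C.[I-]
Why: Mannich-type α-aminomethylation of the ester enolate, N-methylation and E1cB loss of trimethylamine (α-methylenation); the enolate is kept cold to avoid loss of the β-alkoxide, and the dioxolane stereocentre is not touched.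

Step 7
Reactants: 13 methyl 2-[(4S)-2,2-dimethyl-1,3-dioxolan-4-yl]prop-2-enoate
Product: 14 2-[(4S)-2,2-dimethyl-1,3-dioxolan-4-yl]prop-2-enoic acid
Conditions: LiOH, THF/H2O, 0 °C; then 1 M HCl to pH 3, 0 °C
Reagents that add atoms: lithium hydroxide, [Li+].[OH-]
Why: Saponification of the methyl ester under mild conditions that leave the acetonide and the stereocentre intact.

Step 8
Reactants: 15 2-bromoprop-2-en-1-ol
Product: 16 2-[(2-bromoprop-2-en-1-yl)oxy]oxane (racemic)
Conditions: 3,4-dihydro-2H-pyran, pyridinium p-toluenesulfonate (cat.), CH2Cl2, rt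
Reagents that add atoms: 3,4-dihydro-2H-pyran, C1=COCCC1
Why: Acid-catalysed acetalisation gives a tetrahydropyranyl ether that is stable to fluoride, zinc and titanium reagents and is removed by weak acid at the end.

Step 9
Reactants: 4 tert-butyl (2Z)-2-(bromomethyl)-5-(trimethylsilyl)pent-2-en-4-ynoate; 9 3-[(triethylsilyl)oxy]-5-[tri(propan-2-yl)silyl]pent-4-ynal
Product: 18 tert-butyl (3S,4S)-3-ethynyl-4-hydroxy-2-methylidene-6-[(triethylsilyl)oxy]-8-[tri(propan-2-yl)silyl]oct-7-ynoate (C6 epimers), via bis-silylated adduct 17 (not isolated)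
Conditions: CrCl2 (10 mol %), C2-symmetric 3,6-di-tert-butyl-1,8-bis(4-isopropyl-4,5-dihydro-1,3-oxazol-2-yl)-9H-carbazole (12 mol %; the enantiomer that delivers the 4S carbinol, found in a screen with a model aldehyde), Mn powder, Me3SiCl, iPr2NEt, THF, rt; then K2CO3, MeOH, 0 °C
Reagents that add atoms: none
Why: Catalytic asymmetric Nozaki–Hiyama–Kishi 2-(alkoxycarbonyl)allylation, in which the allylchromium species (trivalent chromium, turned over by Mn and Me3SiCl) keeps the tiglate-type geometry and adds at its γ-carbon through a closed chair-like six-membered transition state, which should give the 3,4-syn relationship, while the bis(oxazoline) ligand selects the aldehyde face that gives the 4S carbinol; carbonate methanolysis then removes the O- and C-trimethylsilyl groups but not the triethylsilyl and triisopropylsilyl groups, and the tert-butyl ester does not lactonise.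

Step 10
Reactants: 18 tert-butyl (3S,4S)-3-ethynyl-4-hydroxy-2-methylidene-6-[(triethylsilyl)oxy]-8-[tri(propan-2-yl)silyl]oct-7-ynoate; 14 2-[(4S)-2,2-dimethyl-1,3-dioxolan-4-yl]prop-2-enoic acid
Product: 20 tert-butyl (3S,4S)-4-({2-[(4S)-2,2-dimethyl-1,3-dioxolan-4-yl]prop-2-enoyl}oxy)-3-ethynyl-2-methylidene-6-[(triethylsilyl)oxy]-8-[tri(propan-2-yl)silyl]oct-7-ynoate, via mixed anhydride 19 (not isolated)
Conditions: 2,4,6-trichlorobenzoyl chloride, Et3N, THF, rt; then 18, 4-(dimethylamino)pyridine, toluene, rt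
Reagents that add atoms: none
Why: Yamaguchi esterification installs the final side-chain ester on the still unhindered acyclic carbinol, with no stereocentre affected; having the ester in place early means that no protecting group is needed on the C10 oxygen.

Step 11
Reactants: 20 tert-butyl (3S,4S)-4-({2-[(4S)-2,2-dimethyl-1,3-dioxolan-4-yl]prop-2-enoyl}oxy)-3-ethynyl-2-methylidene-6-[(triethylsilyl)oxy]-8-[tri(propan-2-yl)silyl]oct-7-ynoate; 16 2-[(2-bromoprop-2-en-1-yl)oxy]oxane
Product: 23 tert-butyl (3S,4S)-4-({2-[(4S)-2,2-dimethyl-1,3-dioxolan-4-yl]prop-2-enoyl}oxy)-2-methylidene-3-[(1E)-3-{[(oxan-2-yl)oxy]methyl}buta-1,3-dien-1-yl]-6-[(triethylsilyl)oxy]-8-[tri(propan-2-yl)silyl]oct-7-ynoate, via alkenylzirconocene chloride 21 (not isolated), via alkenylzinc chloride 22 (not isolated)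
Conditions: Cp2Zr(H)Cl (1.3 equiv), THF, rt; then ZnCl2; then 16, Pd(PPh3)4 (5 mol %), THF, rt
Reagents that add atoms: none
Why: Hydrozirconation followed by Negishi coupling: Cp2Zr(H)Cl adds syn and anti-Markovnikov to the terminal alkyne only (the silylated alkyne is inert), and transmetalation to zinc and coupling at zerovalent palladium proceed with retention to give the (E)-configured C2=C3 bond of the diene.

Step 12
Reactants: 23 tert-butyl (3S,4S)-4-({2-[(4S)-2,2-dimethyl-1,3-dioxolan-4-yl]prop-2-enoyl}oxy)-2-methylidene-3-[(1E)-3-{[(oxan-2-yl)oxy]methyl}buta-1,3-dien-1-yl]-6-[(triethylsilyl)oxy]-8-[tri(propan-2-yl)silyl]oct-7-ynoate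
Product: 24 tert-butyl (3S,4S)-4-({2-[(4S)-2,2-dimethyl-1,3-dioxolan-4-yl]prop-2-enoyl}oxy)-6-hydroxy-2-methylidene-3-[(1E)-3-{[(oxan-2-yl)oxy]methyl}buta-1,3-dien-1-yl]oct-7-ynoate (C6 epimers)
Conditions: Bu4NF, AcOH (1:1), THF, 0 °C → rt
Reagents that add atoms: none
Why: Fluoride-mediated desilylation cleaves the alkynyl C–Si and the secondary O–Si bonds, while the acetic acid buffer keeps the liberated carbinol protonated and so suppresses 1,3-acyl migration from the neighbouring ester; the acetal protecting groups are not touched.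

Step 13
Reactants: 24 tert-butyl (3S,4S)-4-({2-[(4S)-2,2-dimethyl-1,3-dioxolan-4-yl]prop-2-enoyl}oxy)-6-hydroxy-2-methylidene-3-[(1E)-3-{[(oxan-2-yl)oxy]methyl}buta-1,3-dien-1-yl]oct-7-ynoate
Product: 26 tert-butyl 2-[(1S,2S,8aR)-2-({2-[(4S)-2,2-dimethyl-1,3-dioxolan-4-yl]prop-2-enoyl}oxy)-7-{[(oxan-2-yl)oxy]methyl}-4-oxo-1,2,3,4,6,8a-hexahydronaphthalen-1-yl]prop-2-enoate, via ynone 25 (not isolated)
Conditions: Dess–Martin periodinane, CH2Cl2, 0 °C → rt; filtration, then toluene, 2,6-di-tert-butyl-4-methylphenol (cat.), 45 °C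
Reagents that add atoms: none
Why: Oxidation of the propargylic carbinol gives the ynone, whose electron-poor C6≡C7 bond adds suprafacially to the C2=C3–C4=C5 diene in a concerted, asynchronous intramolecular [4+2] cycloaddition. The closest known reaction type is the type 1 intramolecular Diels–Alder reaction of 1,7,9-decatrienones and the corresponding dienynones that are activated by a carbonyl group inside the tether. Ring B closes as the cyclohexa-1,4-diene of the cycloadduct, and ring A closes in the fused mode because the four-atom tether C1–C10–C9–C8 joins diene terminus C2 to dienophile carbon C7. The only new stereocentre is C2, controlled by C1: in the reactive conformer C1–H eclipses the diene plane (minimal A1,3 strain), the acrylate sits pseudo-equatorial on the forming ring A and the tether reaches the diene face anti to it, so that C1–H and C2–H end up trans, and the cis C10 acyloxy group (pseudo-axial) does not oppose this. Because the dienophile is an alkyne, there is no endo/exo question and C7 stays trigonal for the next step. The step needs chemoselectivity for the ynone over the two acrylate esters, which should follow from the much lower LUMO of the ynone, from the fact that the acrylate on C1 cannot reach the diene, and from the slow cyclisation of ester-tethered dienophiles.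

Step 14
Reactants: 26 tert-butyl 2-[(1S,2S,8aR)-2-({2-[(4S)-2,2-dimethyl-1,3-dioxolan-4-yl]prop-2-enoyl}oxy)-7-{[(oxan-2-yl)oxy]methyl}-4-oxo-1,2,3,4,6,8a-hexahydronaphthalen-1-yl]prop-2-enoate
Product: 28 tert-butyl 2-[(1S,2S,4aS,8aR)-2-({2-[(4S)-2,2-dimethyl-1,3-dioxolan-4-yl]prop-2-enoyl}oxy)-7-{[(oxan-2-yl)oxy]methyl}-4-oxo-1,2,3,4,4a,5,6,8a-octahydronaphthalen-1-yl]prop-2-enoate (trans-fused), via boron enolate 27 (not isolated)
Conditions: catecholborane (2 equiv), THF, −20 °C → rt; then pH 7 phosphate buffer, 0 °C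
Reagents that add atoms: none
Why: Conjugate reduction of an s-cis enone by catecholborane (unsaturated esters do not react) gives the regiodefined boron enolate C7=C8, which cannot expel the C10 acyloxy group, and protonation on work-up should occur axially on the half-chair of ring A that keeps the C1 substituent equatorial, which places C7–H anti to C2–H (trans ring fusion).

Step 15
Reactants: 28 tert-butyl 2-[(1S,2S,4aS,8aR)-2-({2-[(4S)-2,2-dimethyl-1,3-dioxolan-4-yl]prop-2-enoyl}oxy)-7-{[(oxan-2-yl)oxy]methyl}-4-oxo-1,2,3,4,4a,5,6,8a-octahydronaphthalen-1-yl]prop-2-enoate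
Product: 29 tert-butyl 2-[(1S,2S,4aS,8aS)-2-({2-[(4S)-2,2-dimethyl-1,3-dioxolan-4-yl]prop-2-enoyl}oxy)-4-methylidene-7-{[(oxan-2-yl)oxy]methyl}-1,2,3,4,4a,5,6,8a-octahydronaphthalen-1-yl]prop-2-enoate
Conditions: Zn, CH2Br2, TiCl4 (pre-formed reagent), THF/CH2Cl2, 0 °C → rt
Reagents that add atoms: dibromomethane, BrCBr
Why: Takai–Lombardo methylenation, in which the non-basic zinc/titanium methylene reagent olefinates the hindered ketone without enolisation, so that C7 is not epimerised, the β-acyloxy group is not eliminated and the esters are left alone.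

Step 16
Reactants: 29 tert-butyl 2-[(1S,2S,4aS,8aS)-2-({2-[(4S)-2,2-dimethyl-1,3-dioxolan-4-yl]prop-2-enoyl}oxy)-4-methylidene-7-{[(oxan-2-yl)oxy]methyl}-1,2,3,4,4a,5,6,8a-octahydronaphthalen-1-yl]prop-2-enoate
Product: 30 tert-butyl 2-[(1S,2S,4aS,8aS)-2-{[(3S)-3,4-dihydroxy-2-methylidenebutanoyl]oxy}-7-(hydroxymethyl)-4-methylidene-1,2,3,4,4a,5,6,8a-octahydronaphthalen-1-yl]prop-2-enoate
Conditions: AcOH/THF/H2O (3:1:1), 40 °C
Reagents that add atoms: none
Why: Acid-catalysed acetal hydrolysis removes the oxan-2-yl ether and the isopropylidene acetal, while the tert-butyl ester and the 1,1-disubstituted alkenes should survive this weak acid.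

Step 17
Reactants: 30 tert-butyl 2-[(1S,2S,4aS,8aS)-2-{[(3S)-3,4-dihydroxy-2-methylidenebutanoyl]oxy}-7-(hydroxymethyl)-4-methylidene-1,2,3,4,4a,5,6,8a-octahydronaphthalen-1-yl]prop-2-enoate
Product: 32 2-[(1S,2S,4aS,8aS)-2-{[(3S)-3,4-dihydroxy-2-methylidenebutanoyl]oxy}-7-(hydroxymethyl)-4-methylidene-1,2,3,4,4a,5,6,8a-octahydronaphthalen-1-yl]prop-2-enoic acid (CNP0460913.1), via persilylated intermediate 31 (not isolated)
Conditions: Me3SiOSO2CF3 (6 equiv), 2,6-lutidine (8 equiv), CH2Cl2, 0 °C → rt; then aq. citric acid, MeOH, 0 °C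
Reagents that add atoms: none
Why: Silyl-triflate-mediated tert-butyl ester cleavage (O-silylation of the ester carbonyl, loss of 2-methylpropene with the hindered base taking the proton) gives the silyl ester without free strong acid that could protonate the exocyclic alkene, and mild aqueous acid then hydrolyses the silyl ester and the transient silyl ethers; base is avoided because the dihydroxy ester side chain would lactonise.

Compound list
1 | 3-(trimethylsilyl)prop-2-ynal | C[Si](C)(C)C#CC=O | starting material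
2 | tert-butyl prop-2-enoate | C=CC(=O)OC(C)(C)C | starting material
3 | tert-butyl 2-[1-hydroxy-3-(trimethylsilyl)prop-2-yn-1-yl]prop-2-enoate (racemic) | C=C(C(=O)OC(C)(C)C)C(O)C#C[Si](C)(C)C | intermediate
4 | tert-butyl (2Z)-2-(bromomethyl)-5-(trimethylsilyl)pent-2-en-4-ynoate | BrC/C(=C\C#C[Si](C)(C)C)C(=O)OC(C)(C)C | intermediate
5 | 3-[tri(propan-2-yl)silyl]prop-2-ynal | CC(C)[Si](C(C)C)(C(C)C)C#CC=O | starting material
6 | ethyl acetate | CCOC(C)=O | starting material
7 | ethyl 3-hydroxy-5-[tri(propan-2-yl)silyl]pent-4-ynoate (racemic) | CCOC(=O)CC(O)C#C[Si](C(C)C)(C(C)C)C(C)C | intermediate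
8 | ethyl 3-[(triethylsilyl)oxy]-5-[tri(propan-2-yl)silyl]pent-4-ynoate (racemic) | CCOC(=O)CC(O[Si](CC)(CC)CC)C#C[Si](C(C)C)(C(C)C)C(C)C | intermediate
9 | 3-[(triethylsilyl)oxy]-5-[tri(propan-2-yl)silyl]pent-4-ynal (racemic) | O=CCC(O[Si](CC)(CC)CC)C#C[Si](C(C)C)(C(C)C)C(C)C | intermediate
10 | methyl [(4S)-2,2-dimethyl-1,3-dioxolan-4-yl]acetate | COC(=O)C[C@H]1COC(C)(C)O1 | starting material
11 | methyl 3-(dimethylamino)-2-[2,2-dimethyl-1,3-dioxolan-4-yl]propanoate (Mannich base, dioxolane centre as in 10, C2 epimers) | COC(=O)C(CN(C)C)[C@H]1COC(C)(C)O1 | intermediate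
12 | trimethylammonium iodide of 11 (N-methylated Mannich base) | COC(=O)C(C[N+](C)(C)C)[C@H]1COC(C)(C)O1.[I-] | intermediate
13 | methyl 2-[(4S)-2,2-dimethyl-1,3-dioxolan-4-yl]prop-2-enoate | COC(=O)C(=C)[C@H]1COC(C)(C)O1 | intermediate
14 | 2-[(4S)-2,2-dimethyl-1,3-dioxolan-4-yl]prop-2-enoic acid | OC(=O)C(=C)[C@H]1COC(C)(C)O1 | intermediate
15 | 2-bromoprop-2-en-1-ol | OCC(Br)=C | starting material
16 | 2-[(2-bromoprop-2-en-1-yl)oxy]oxane (racemic) | BrC(=C)COC1CCCCO1 | intermediate
17 | tert-butyl (3R,4S)-2-methylidene-6-[(triethylsilyl)oxy]-4-[(trimethylsilyl)oxy]-3-[(trimethylsilyl)ethynyl]-8-[tri(propan-2-yl)silyl]oct-7-ynoate (C6 epimers) | C=C(C(=O)OC(C)(C)C)[C@@H]([C@@H](O[Si](C)(C)C)CC(O[Si](CC)(CC)CC)C#C[Si](C(C)C)(C(C)C)C(C)C)C#C[Si](C)(C)C | intermediate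
18 | tert-butyl (3S,4S)-3-ethynyl-4-hydroxy-2-methylidene-6-[(triethylsilyl)oxy]-8-[tri(propan-2-yl)silyl]oct-7-ynoate (C6 epimers) | C=C(C(=O)OC(C)(C)C)[C@@H]([C@@H](O)CC(O[Si](CC)(CC)CC)C#C[Si](C(C)C)(C(C)C)C(C)C)C#C | intermediate
19 | mixed anhydride of 14 and 2,4,6-trichlorobenzoic acid | C=C(C(=O)OC(=O)c1c(Cl)cc(Cl)cc1Cl)[C@H]1COC(C)(C)O1 | intermediate
20 | tert-butyl (3S,4S)-4-({2-[(4S)-2,2-dimethyl-1,3-dioxolan-4-yl]prop-2-enoyl}oxy)-3-ethynyl-2-methylidene-6-[(triethylsilyl)oxy]-8-[tri(propan-2-yl)silyl]oct-7-ynoate (C6 epimers) | C=C(C(=O)OC(C)(C)C)[C@@H]([C@@H](OC(=O)C(=C)[C@H]1COC(C)(C)O1)CC(O[Si](CC)(CC)CC)C#C[Si](C(C)C)(C(C)C)C(C)C)C#C | intermediate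
21 | (E)-alkenylzirconocene chloride from 20 (Zr on the terminal alkyne carbon) | C=C(C(=O)OC(C)(C)C)[C@@H]([C@@H](OC(=O)C(=C)[C@H]1COC(C)(C)O1)CC(O[Si](CC)(CC)CC)C#C[Si](C(C)C)(C(C)C)C(C)C)/C=C/[Zr](Cl)(C1C=CC=C1)C1C=CC=C1 | intermediate
22 | (E)-alkenylzinc chloride from 21 | C=C(C(=O)OC(C)(C)C)[C@@H]([C@@H](OC(=O)C(=C)[C@H]1COC(C)(C)O1)CC(O[Si](CC)(CC)CC)C#C[Si](C(C)C)(C(C)C)C(C)C)/C=C/[Zn]Cl | intermediate
23 | tert-butyl (3S,4S)-4-({2-[(4S)-2,2-dimethyl-1,3-dioxolan-4-yl]prop-2-enoyl}oxy)-2-methylidene-3-[(1E)-3-{[(oxan-2-yl)oxy]methyl}buta-1,3-dien-1-yl]-6-[(triethylsilyl)oxy]-8-[tri(propan-2-yl)silyl]oct-7-ynoate (C6 and acetal epimers) | C=C(C(=O)OC(C)(C)C)[C@@H]([C@@H](OC(=O)C(=C)[C@H]1COC(C)(C)O1)CC(O[Si](CC)(CC)CC)C#C[Si](C(C)C)(C(C)C)C(C)C)/C=C/C(=C)COC1CCCCO1 | intermediate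
24 | tert-butyl (3S,4S)-4-({2-[(4S)-2,2-dimethyl-1,3-dioxolan-4-yl]prop-2-enoyl}oxy)-6-hydroxy-2-methylidene-3-[(1E)-3-{[(oxan-2-yl)oxy]methyl}buta-1,3-dien-1-yl]oct-7-ynoate (C6 and acetal epimers) | C=C(C(=O)OC(C)(C)C)[C@@H]([C@@H](OC(=O)C(=C)[C@H]1COC(C)(C)O1)CC(O)C#C)/C=C/C(=C)COC1CCCCO1 | intermediate
25 | tert-butyl (3S,4S)-4-({2-[(4S)-2,2-dimethyl-1,3-dioxolan-4-yl]prop-2-enoyl}oxy)-2-methylidene-3-[(1E)-3-{[(oxan-2-yl)oxy]methyl}buta-1,3-dien-1-yl]-6-oxooct-7-ynoate (acetal epimers) | C=C(C(=O)OC(C)(C)C)[C@@H]([C@@H](OC(=O)C(=C)[C@H]1COC(C)(C)O1)CC(=O)C#C)/C=C/C(=C)COC1CCCCO1 | intermediate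
26 | tert-butyl 2-[(1S,2S,8aR)-2-({2-[(4S)-2,2-dimethyl-1,3-dioxolan-4-yl]prop-2-enoyl}oxy)-7-{[(oxan-2-yl)oxy]methyl}-4-oxo-1,2,3,4,6,8a-hexahydronaphthalen-1-yl]prop-2-enoate (acetal epimers) | C=C(C(=O)OC(C)(C)C)[C@@H]1[C@H]2C=C(COC3CCCCO3)CC=C2C(=O)C[C@@H]1OC(=O)C(=C)[C@H]1COC(C)(C)O1 | intermediate
27 | catecholboron enolate (C7=C8, naphthalene C4=C4a) from 26 | C=C(C(=O)OC(C)(C)C)[C@@H]1[C@H]2C=C(COC3CCCCO3)CCC2=C(OB3Oc4ccccc4O3)C[C@@H]1OC(=O)C(=C)[C@H]1COC(C)(C)O1 | intermediate
28 | tert-butyl 2-[(1S,2S,4aS,8aR)-2-({2-[(4S)-2,2-dimethyl-1,3-dioxolan-4-yl]prop-2-enoyl}oxy)-7-{[(oxan-2-yl)oxy]methyl}-4-oxo-1,2,3,4,4a,5,6,8a-octahydronaphthalen-1-yl]prop-2-enoate (trans-fused, acetal epimers) | C=C(C(=O)OC(C)(C)C)[C@@H]1[C@H]2C=C(COC3CCCCO3)CC[C@@H]2C(=O)C[C@@H]1OC(=O)C(=C)[C@H]1COC(C)(C)O1 | intermediate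
29 | tert-butyl 2-[(1S,2S,4aS,8aS)-2-({2-[(4S)-2,2-dimethyl-1,3-dioxolan-4-yl]prop-2-enoyl}oxy)-4-methylidene-7-{[(oxan-2-yl)oxy]methyl}-1,2,3,4,4a,5,6,8a-octahydronaphthalen-1-yl]prop-2-enoate (acetal epimers) | C=C(C(=O)OC(C)(C)C)[C@@H]1[C@H]2C=C(COC3CCCCO3)CC[C@@H]2C(=C)C[C@@H]1OC(=O)C(=C)[C@H]1COC(C)(C)O1 | intermediate
30 | tert-butyl 2-[(1S,2S,4aS,8aS)-2-{[(3S)-3,4-dihydroxy-2-methylidenebutanoyl]oxy}-7-(hydroxymethyl)-4-methylidene-1,2,3,4,4a,5,6,8a-octahydronaphthalen-1-yl]prop-2-enoate | C=C(C(=O)OC(C)(C)C)[C@@H]1[C@H]2C=C(CO)CC[C@@H]2C(=C)C[C@@H]1OC(=O)C(=C)[C@H](O)CO | intermediate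
31 | trimethylsilyl ester of the target acid with its three hydroxyl groups as trimethylsilyl ethers | C=C(C(=O)O[Si](C)(C)C)[C@@H]1[C@H]2C=C(CO[Si](C)(C)C)CC[C@@H]2C(=C)C[C@@H]1OC(=O)C(=C)[C@H](O[Si](C)(C)C)CO[Si](C)(C)C | intermediate
32 | 2-[(1S,2S,4aS,8aS)-2-{[(3S)-3,4-dihydroxy-2-methylidenebutanoyl]oxy}-7-(hydroxymethyl)-4-methylidene-1,2,3,4,4a,5,6,8a-octahydronaphthalen-1-yl]prop-2-enoic acid | C=C(C(=O)O)[C@@H]1[C@H]2C=C(CO)CC[C@@H]2C(=C)C[C@@H]1OC(=O)C(=C)[C@H](O)CO | target

Total step count: 17. Longest linear sequence: 12 steps (steps 3, 4, 5 and 9 to 17, from compound 5).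

Steps most likely to fail

Step 9. The risk is insufficient enantio- or diastereocontrol of the chromium-catalysed allylation with a γ-alkynyl allyl bromide, or attack of the metallated enyne through its distal position. The fallback secures the absolute configuration by separation instead of catalysis and sets out from 4 and 9. The same chromium-catalysed allylation is run without the chiral ligand (CrCl2 cat., Mn, Me3SiCl, THF), which should keep the syn selectivity of the cyclic transition state but gives both enantiomeric series: 17 together with tert-butyl (3S,4R)-2-methylidene-6-[(triethylsilyl)oxy]-4-[(trimethylsilyl)oxy]-3-[(trimethylsilyl)ethynyl]-8-[tri(propan-2-yl)silyl]oct-7-ynoate F1. Methanolysis (K2CO3, MeOH) gives 18 and tert-butyl (3R,4R)-3-ethynyl-4-hydroxy-2-methylidene-6-[(triethylsilyl)oxy]-8-[tri(propan-2-yl)silyl]oct-7-ynoate F2. Yamaguchi esterification with the enantiopure acid 14, which the route needs anyway, turns the pair into 20 and the diastereomeric (3R,4R) ester F3, which are separated by preparative chromatography. The route is rejoined at 20.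

Step 14. The risk is competing reduction of the two acrylate esters, or protonation of the enolate from the wrong face; the latter cannot be corrected afterwards, because base would eliminate the C10 acyloxy group. The fallback separates reduction from protonation and sets out from 26. Rhodium-catalysed 1,4-hydrosilylation of the enone ((Ph3P)3RhCl cat., Et3SiH, benzene, rt) gives the isolable, regiodefined triethylsilyl enol ether F4. It is then protonated under kinetic control at low temperature with a freely chosen proton source (HF·pyridine, THF, −78 °C), and the route comes back at 28.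

Step 13. The risk is polymerisation or β-elimination of the terminal ynone before it cyclises, or oxidation of the 1,4-cyclohexadiene to an arene. The fallback reverses the order of oxidation and cycloaddition and sets out from 24. The unactivated dienyne carbinol is cyclised by a cationic complex of monovalent rhodium ([RhCl(cod)]2 cat., AgSbF6, CH2Cl2, rt), a known metal-catalysed intramolecular [4+2] cycloaddition of dienynes, to the bicyclic dienol F5; C2 should again be controlled by C1. Dess–Martin oxidation of the dienol then gives 26, where the route is rejoined.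

Further compounds
F1 | step 9 | tert-butyl (3S,4R)-2-methylidene-6-[(triethylsilyl)oxy]-4-[(trimethylsilyl)oxy]-3-[(trimethylsilyl)ethynyl]-8-[tri(propan-2-yl)silyl]oct-7-ynoate | C=C(C(=O)OC(C)(C)C)[C@H]([C@H](O[Si](C)(C)C)CC(O[Si](CC)(CC)CC)C#C[Si](C(C)C)(C(C)C)C(C)C)C#C[Si](C)(C)C
F2 | step 9 | tert-butyl (3R,4R)-3-ethynyl-4-hydroxy-2-methylidene-6-[(triethylsilyl)oxy]-8-[tri(propan-2-yl)silyl]oct-7-ynoate | C=C(C(=O)OC(C)(C)C)[C@H]([C@H](O)CC(O[Si](CC)(CC)CC)C#C[Si](C(C)C)(C(C)C)C(C)C)C#C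
F3 | step 9 | tert-butyl (3R,4R)-4-({2-[(4S)-2,2-dimethyl-1,3-dioxolan-4-yl]prop-2-enoyl}oxy)-3-ethynyl-2-methylidene-6-[(triethylsilyl)oxy]-8-[tri(propan-2-yl)silyl]oct-7-ynoate | C=C(C(=O)OC(C)(C)C)[C@H]([C@H](OC(=O)C(=C)[C@H]1COC(C)(C)O1)CC(O[Si](CC)(CC)CC)C#C[Si](C(C)C)(C(C)C)C(C)C)C#C
F4 | step 14 | triethylsilyl enol ether (C7=C8) of ketone 28 | C=C(C(=O)OC(C)(C)C)[C@@H]1[C@H]2C=C(COC3CCCCO3)CCC2=C(O[Si](CC)(CC)CC)C[C@@H]1OC(=O)C(=C)[C@H]1COC(C)(C)O1
F5 | step 13 | bicyclic dienol, the C8 carbinol corresponding to dienone 26 (carbinol epimers) | C=C(C(=O)OC(C)(C)C)[C@@H]1[C@H]2C=C(COC3CCCCO3)CC=C2C(O)C[C@@H]1OC(=O)C(=C)[C@H]1COC(C)(C)O1
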